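**Strategy.** Everything rests on opening the cyclohexanone ring at the bond between its quaternary carbon C1' and the methyl-bearing C6' (cyclohexyl locants as in the name; side chain C1 to C5 counted from the quinone). C1' lies β to the carbinol carbon C4, so raising C4 to an ester turns C1' into the β-carbon of a Z-enoate, while the CH(CH3) at C6' is a masked terminal vinyl group. One iron hydride hydrogen atom transfer then makes the C6' methyl, closes the ring by 6-exo radical conjugate addition and sets C1' and C6'. Allylic strain between C2'–H and the Z-ester fixes the attacked face. The precursor is an acyclic aldol-derived dienoate with the ring ketone masked as a silyl ether.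

Key step: step 8

Remark: the enantiomer of the sulfonamide ligand in step 19 that delivers the alkenyl group to the Re face of the aldehyde is to be fixed on a model aldehyde before use.

**Step 1**
Reactants: 1 (4S)-4-benzyl-3-propanoyl-1,3-oxazolidin-2-one; 2 pent-4-enal
Product: 4 (4S)-4-benzyl-3-[(2S,3R)-3-hydroxy-2-methylhept-6-enoyl]-1,3-oxazolidin-2-one, via dibutylboron Z-enolate 3 (not isolated)
Conditions: Bu2BOTf, i-Pr2NEt, CH2Cl2, 0 °C; 2, −78 → 0 °C; H2O2, MeOH, pH 7 buffer
Reagents that add atoms: none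
Why: Evans syn aldol, in which Z-enolate 3 reacts through a Zimmerman–Traxler chair on the face away from the benzyl group, setting the permanent C2' methyl centre (2S here) and the temporary C3' carbinol (3R).

**Step 2**
Reactants: 4 (4S)-4-benzyl-3-[(2S,3R)-3-hydroxy-2-methylhept-6-enoyl]-1,3-oxazolidin-2-one
Product: 5 (4S)-4-benzyl-3-[(2S,3R)-3-(tert-butyldimethylsilyloxy)-2-methylhept-6-enoyl]-1,3-oxazolidin-2-one
Conditions: TBSOTf, 2,6-lutidine, CH2Cl2, −78 → 0 °C
Reagents that add atoms: tert-butyldimethylsilyl triflate CC(C)(C)[Si](C)(C)OS(=O)(=O)C(F)(F)F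
Why: Silylation of the secondary alcohol with a silyl triflate and a hindered base touches no stereocentre and blocks retro-aldol cleavage.

**Step 3**
Reactants: 5 (4S)-4-benzyl-3-[(2S,3R)-3-(tert-butyldimethylsilyloxy)-2-methylhept-6-enoyl]-1,3-oxazolidin-2-one
Product: 6 (2R,3R)-3-(tert-butyldimethylsilyloxy)-2-methylhept-6-en-1-ol
Conditions: LiBH4, MeOH (1 equiv), THF, 0 °C
Reagents that add atoms: none
Why: Reductive removal of the auxiliary, in which LiBH4 attacks the exocyclic imide carbonyl and releases the primary alcohol without epimerisation at C2.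

**Step 4**
Reactants: 6 (2R,3R)-3-(tert-butyldimethylsilyloxy)-2-methylhept-6-en-1-ol
Product: 7 (2S,3R)-3-(tert-butyldimethylsilyloxy)-2-methylhept-6-enal
Conditions: Dess–Martin periodinane, NaHCO3, CH2Cl2, 0 °C → rt
Reagents that add atoms: none
Why: Dess–Martin oxidation under buffered, non-basic conditions should give the α-branched aldehyde without epimerisation.

**Step 5**
Reactants: 7 (2S,3R)-3-(tert-butyldimethylsilyloxy)-2-methylhept-6-enal
Product: 8 tert-butyl{[(3R,4R)-1,1-dibromo-3-methylocta-1,7-dien-4-yl]oxy}dimethylsilane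
Conditions: CBr4, PPh3, CH2Cl2, 0 °C
Reagents that add atoms: carbon tetrabromide BrC(Br)(Br)Br
Why: First stage of the Corey–Fuchs homologation, a Wittig-type reaction of the dibromomethylene ylide formed in situ.

**Step 6**
Reactants: 8 tert-butyl{[(3R,4R)-1,1-dibromo-3-methylocta-1,7-dien-4-yl]oxy}dimethylsilane
Product: 10 methyl (4R,5R)-5-(tert-butyldimethylsilyloxy)-4-methylnon-8-en-2-ynoate, via lithium acetylide 9 (not isolated)
Conditions: n-BuLi (2.1 equiv), THF, −78 °C; ClCO2Me, −78 → 0 °C
Reagents that add atoms: methyl chloroformate COC(=O)Cl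
Why: Second stage of the Corey–Fuchs sequence, in which bromine–lithium exchange and Fritsch–Buttenberg–Wiechell rearrangement give acetylide 9, which the chloroformate acylates.

**Step 7**
Reactants: 10 methyl (4R,5R)-5-(tert-butyldimethylsilyloxy)-4-methylnon-8-en-2-ynoate
Product: 12 methyl (2Z,4R,5R)-5-(tert-butyldimethylsilyloxy)-3,4-dimethylnona-2,8-dienoate, via alkenylcuprate 11 (not isolated)
Conditions: Me2CuLi (from MeLi, CuI), THF, −78 °C; MeOH quench at −78 °C
Reagents that add atoms: lithium dimethylcuprate [Li+].C[Cu-]C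
Why: Syn carbocupration of the ynoate puts the new methyl and copper on the same side, so protonation of 11 at low temperature with retention gives the Z-enoate with the chain and CO2Me cis.

**Step 8**
Reactants: 12 methyl (2Z,4R,5R)-5-(tert-butyldimethylsilyloxy)-3,4-dimethylnona-2,8-dienoate
Product: 15 methyl 2-[(1S,2R,3R,6R)-3-(tert-butyldimethylsilyloxy)-1,2,6-trimethylcyclohexyl]acetate, via secondary alkyl radical 13 (not isolated), via α-ester radical 14 (not isolated)
Conditions: Fe(acac)3 (0.5 equiv), PhSiH3 (slow addition), EtOH/ethylene glycol 5:1, 60 °C, 0.02 M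
Reagents that add atoms: none
Why: Fe(acac)3 and PhSiH3 in ethanol give an iron hydride that transfers a hydrogen atom to the terminal CH2 (Markovnikov), so the C6' methyl and the secondary radical 13 arise together; 13 adds to C1', the β-carbon of the Z-enoate, and the α-ester radical 14 is reduced and protonated. The closest known reaction type is the iron hydride reductive olefin coupling (hydrogen atom transfer Giese reaction) in its intramolecular form. The cyclohexane closes 6-exo-trig, the polarity-matched mode for a nucleophilic alkyl radical and an electron-poor β-carbon, whereas 7-endo attack at the α-carbon is mismatched. C1' is controlled by the C2' stereocentre: allylic 1,3-strain with the Z-CO2Me holds C2'–H in the enoate plane, the tether through C3' then reaches only the face anti to the C2' methyl, and the chair with OTBS and C2'-CH3 equatorial puts the C1' methyl axial and CH2CO2Me equatorial. C6' is controlled by the same chair, its methyl pseudo-equatorial because the pseudo-axial alternative meets the Z-ester and the axial hydrogens at C2' and C4'; this is the less secure of the two selectivities. The step needs 6-exo closure to outrun 1,5-hydrogen transfer from the allylic C2'–H and direct reduction of 13, which the conjugated acceptor, dilution and slow silane delivery should favour.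

**Step 9**
Reactants: 15 methyl 2-[(1S,2R,3R,6R)-3-(tert-butyldimethylsilyloxy)-1,2,6-trimethylcyclohexyl]acetate
Product: 16 2-[(1S,2R,3R,6R)-3-(tert-butyldimethylsilyloxy)-1,2,6-trimethylcyclohexyl]ethan-1-ol
Conditions: LiAlH4, THF, 0 °C
Reagents that add atoms: none
Why: Hydride reduction of the ester to the primary alcohol leaves the silyl ether and the ring stereocentres untouched.

**Step 10**
Reactants: 16 2-[(1S,2R,3R,6R)-3-(tert-butyldimethylsilyloxy)-1,2,6-trimethylcyclohexyl]ethan-1-ol
Product: 17 (1R,2R,3S,4R)-3-(2-hydroxyethyl)-2,3,4-trimethylcyclohexan-1-ol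
Conditions: TBAF, THF, 50 °C
Reagents that add atoms: none
Why: Fluoride cleaves the Si–O bond of the hindered secondary silyl ether.

**Step 11**
Reactants: 17 (1R,2R,3S,4R)-3-(2-hydroxyethyl)-2,3,4-trimethylcyclohexan-1-ol
Product: 18 2-[(1S,2R,6R)-1,2,6-trimethyl-3-oxocyclohexyl]acetaldehyde
Conditions: Dess–Martin periodinane (3 equiv), NaHCO3, CH2Cl2, rt
Reagents that add atoms: none
Why: Double Dess–Martin oxidation turns both alcohols into carbonyl groups in one operation under buffered conditions that should not epimerise the α-methyl ketone centre C2'.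

**Step 12**
Reactants: 19 orcinol (5-methylbenzene-1,3-diol)
Product: 20 4-chloro-5-methylbenzene-1,3-diol
Conditions: SO2Cl2 (1.0 equiv), Et2O, 0 °C
Reagents that add atoms: sulfuryl chloride O=S(=O)(Cl)Cl
Why: Electrophilic aromatic chlorination should go to the position para to one hydroxyl and ortho to the methyl group, the position between the two hydroxyls being more hindered.

**Step 13**
Reactants: 20 4-chloro-5-methylbenzene-1,3-diol
Product: 21 2-chloro-1,5-bis(methoxymethoxy)-3-methylbenzene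
Conditions: MOMCl, i-Pr2NEt, CH2Cl2, 0 °C → rt
Reagents that add atoms: chloromethyl methyl ether COCCl
Why: O-Alkylation gives the bis(methoxymethyl) ether, which protects the phenols and directs the later ortho-lithiation.

**Step 14**
Reactants: 22 but-2-yn-1-ol
Product: 24 (2E)-3-iodobut-2-en-1-ol, via alkenylzirconocene 23 (not isolated)
Conditions: i-Bu2AlH (2 equiv), Cp2ZrCl2, THF, 0 °C → rt; I2, −78 → 0 °C
Reagents that add atoms: iodine II
Why: Hydrozirconation–iodination, in which syn addition of Zr–H (Cp2Zr(H)Cl made in situ) places zirconium on the methyl-bearing alkyne carbon remote from the aluminium alkoxide and iodinolysis with retention gives the E-iodoalkene.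

**Step 15**
Reactants: 24 (2E)-3-iodobut-2-en-1-ol
Product: 25 (2E)-1-bromo-3-iodobut-2-ene
Conditions: CBr4, PPh3, CH2Cl2, 0 °C
Reagents that add atoms: carbon tetrabromide BrC(Br)(Br)Br
Why: Appel bromination of the primary allylic alcohol by SN2 displacement of the oxyphosphonium ion, without allylic shift or change of alkene geometry.

**Step 16**
Reactants: 21 2-chloro-1,5-bis(methoxymethoxy)-3-methylbenzene; 25 (2E)-1-bromo-3-iodobut-2-ene
Product: 28 2-chloro-4-[(2E)-3-iodobut-2-en-1-yl]-3,5-bis(methoxymethoxy)-1-methylbenzene, via aryllithium 26 (not isolated), via arylcopper 27 (not isolated)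
Conditions: n-BuLi, THF, 0 °C; CuBr·SMe2, −78 °C; 25, −78 → 0 °C
Reagents that add atoms: none
Why: Directed ortho-lithiation between the two methoxymethoxy groups, transmetallation to the arylcopper and SN2 allylation at the unhindered CH2Br terminus, which is expected to be faster than any reaction at the vinyl iodide.

**Step 17**
Reactants: 28 2-chloro-4-[(2E)-3-iodobut-2-en-1-yl]-3,5-bis(methoxymethoxy)-1-methylbenzene
Product: 29 4-chloro-2-[(2E)-3-iodobut-2-en-1-yl]-5-methylbenzene-1,3-diol
Conditions: HCl (cat.), MeOH, 40 °C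
Reagents that add atoms: none
Why: Acid-catalysed acetal exchange with methanol frees both phenols at a stage where the only alkene is a vinyl iodide deactivated towards protonation.

**Step 18**
Reactants: 29 4-chloro-2-[(2E)-3-iodobut-2-en-1-yl]-5-methylbenzene-1,3-diol
Product: 30 {[4-chloro-2-[(2E)-3-iodobut-2-en-1-yl]-5-methyl-1,3-phenylene]bis(oxy)}bis[tert-butyl(dimethyl)silane]
Conditions: TBSOTf, 2,6-lutidine, CH2Cl2, 0 °C
Reagents that add atoms: tert-butyldimethylsilyl triflate CC(C)(C)[Si](C)(C)OS(=O)(=O)C(F)(F)F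
Why: Silylation of both hindered phenols with the silyl triflate gives a protecting group that fluoride can remove at the end without acid.

**Step 19**
Reactants: 18 2-[(1S,2R,6R)-1,2,6-trimethyl-3-oxocyclohexyl]acetaldehyde; 30 {[4-chloro-2-[(2E)-3-iodobut-2-en-1-yl]-5-methyl-1,3-phenylene]bis(oxy)}bis[tert-butyl(dimethyl)silane]
Product: 32 (2R,3S,4R)-3-[(2S,3E)-5-{2,6-bis(tert-butyldimethylsilyloxy)-3-chloro-4-methylphenyl}-2-hydroxy-3-methylpent-3-en-1-yl]-2,3,4-trimethylcyclohexan-1-one, via alkenylchromium 31 (not isolated)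
Conditions: CrCl2, chiral ligand N-[2-(4-isopropyl-4,5-dihydro-1,3-oxazol-2-yl)-6-methoxyphenyl]methanesulfonamide, Et3N, NiCl2 (cat.), THF, rt
Reagents that add atoms: none
Why: Nozaki–Hiyama–Kishi reaction, in which NiCl2-catalysed formation of alkenylchromium 31 keeps the E geometry and 31 adds to the aldehyde but not to the hindered ketone, the sulfonamide-bound chromium being expected to deliver the alkenyl group to the Re face and so set the (S)-carbinol by reagent control.

**Step 20**
Reactants: 32 (2R,3S,4R)-3-[(2S,3E)-5-{2,6-bis(tert-butyldimethylsilyloxy)-3-chloro-4-methylphenyl}-2-hydroxy-3-methylpent-3-en-1-yl]-2,3,4-trimethylcyclohexan-1-one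
Product: 33 4-chloro-2-[(2E,4S)-4-hydroxy-3-methyl-5-[(1S,2R,6R)-1,2,6-trimethyl-3-oxocyclohexyl]pent-2-en-1-yl]-5-methylbenzene-1,3-diol
Conditions: TBAF, AcOH, THF, 0 °C
Reagents that add atoms: none
Why: Buffered fluoride cleaves the two aryl silyl ethers quickly and without the base that could epimerise C2' or the acid that could ionise the allylic alcohol.

**Step 21**
Reactants: 33 4-chloro-2-[(2E,4S)-4-hydroxy-3-methyl-5-[(1S,2R,6R)-1,2,6-trimethyl-3-oxocyclohexyl]pent-2-en-1-yl]-5-methylbenzene-1,3-diol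
Product: 34 5-chloro-2-hydroxy-3-[(2E,4S)-4-hydroxy-3-methyl-5-[(1S,2R,6R)-1,2,6-trimethyl-3-oxocyclohexyl]pent-2-en-1-yl]-6-methylcyclohexa-2,5-diene-1,4-dione
Conditions: Fremy's salt (KSO3)2NO (2.5 equiv), KH2PO4 buffer, acetone/H2O, 0 °C → rt
Reagents that add atoms: Fremy's salt [K+].[K+].[O-]S(=O)(=O)N([O])S(=O)(=O)[O-]
Why: Teuber oxidation, in which the nitroxyl radical makes a phenoxyl radical, a second equivalent attacks the only free ring position (para to one hydroxyl, ortho to the other) and loss of imidodisulfonate gives the 2-hydroxy-1,4-benzoquinone.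

**Compound list**

1 | (4S)-4-benzyl-3-propanoyl-1,3-oxazolidin-2-one | CCC(=O)N1[C@@H](Cc2ccccc2)COC1=O | starting material
2 | pent-4-enal | C=CCCC=O | starting material
3 | dibutylboron Z-enolate of 1 (not isolated) | C/C=C(\OB(CCCC)CCCC)N1[C@@H](Cc2ccccc2)COC1=O | intermediate
4 | (4S)-4-benzyl-3-[(2S,3R)-3-hydroxy-2-methylhept-6-enoyl]-1,3-oxazolidin-2-one | C=CCC[C@@H](O)[C@H](C)C(=O)N1[C@@H](Cc2ccccc2)COC1=O | intermediate
5 | (4S)-4-benzyl-3-[(2S,3R)-3-(tert-butyldimethylsilyloxy)-2-methylhept-6-enoyl]-1,3-oxazolidin-2-one | C=CCC[C@@H](O[Si](C)(C)C(C)(C)C)[C@H](C)C(=O)N1[C@@H](Cc2ccccc2)COC1=O | intermediate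
6 | (2R,3R)-3-(tert-butyldimethylsilyloxy)-2-methylhept-6-en-1-ol | C=CCC[C@@H](O[Si](C)(C)C(C)(C)C)[C@H](C)CO | intermediate
7 | (2S,3R)-3-(tert-butyldimethylsilyloxy)-2-methylhept-6-enal | C=CCC[C@@H](O[Si](C)(C)C(C)(C)C)[C@H](C)C=O | intermediate
8 | tert-butyl{[(3R,4R)-1,1-dibromo-3-methylocta-1,7-dien-4-yl]oxy}dimethylsilane | C=CCC[C@@H](O[Si](C)(C)C(C)(C)C)[C@H](C)C=C(Br)Br | intermediate
9 | lithium acetylide from 8 (not isolated) | C=CCC[C@@H](O[Si](C)(C)C(C)(C)C)[C@H](C)C#C[Li] | intermediate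
10 | methyl (4R,5R)-5-(tert-butyldimethylsilyloxy)-4-methylnon-8-en-2-ynoate | C=CCC[C@@H](O[Si](C)(C)C(C)(C)C)[C@H](C)C#CC(=O)OC | intermediate
11 | lithium alkenyl(methyl)cuprate from 10 (not isolated) | C=CCC[C@@H](O[Si](C)(C)C(C)(C)C)[C@H](C)/C(C)=C(\C(=O)OC)[Cu-]C.[Li+] | intermediate
12 | methyl (2Z,4R,5R)-5-(tert-butyldimethylsilyloxy)-3,4-dimethylnona-2,8-dienoate | C=CCC[C@@H](O[Si](C)(C)C(C)(C)C)[C@H](C)/C(C)=C\C(=O)OC | intermediate
13 | secondary alkyl radical at C6' (not isolated) | C[CH]CC[C@@H](O[Si](C)(C)C(C)(C)C)[C@H](C)/C(C)=C\C(=O)OC | intermediate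
14 | cyclised α-ester radical (not isolated) | COC(=O)[CH][C@@]1(C)[C@H](C)CC[C@@H](O[Si](C)(C)C(C)(C)C)[C@@H]1C | intermediate
15 | methyl 2-[(1S,2R,3R,6R)-3-(tert-butyldimethylsilyloxy)-1,2,6-trimethylcyclohexyl]acetate | COC(=O)C[C@@]1(C)[C@H](C)CC[C@@H](O[Si](C)(C)C(C)(C)C)[C@@H]1C | intermediate
16 | 2-[(1S,2R,3R,6R)-3-(tert-butyldimethylsilyloxy)-1,2,6-trimethylcyclohexyl]ethan-1-ol | OCC[C@@]1(C)[C@H](C)CC[C@@H](O[Si](C)(C)C(C)(C)C)[C@@H]1C | intermediate
17 | (1R,2R,3S,4R)-3-(2-hydroxyethyl)-2,3,4-trimethylcyclohexan-1-ol | OCC[C@@]1(C)[C@H](C)CC[C@@H](O)[C@@H]1C | intermediate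
18 | 2-[(1S,2R,6R)-1,2,6-trimethyl-3-oxocyclohexyl]acetaldehyde | O=CC[C@@]1(C)[C@H](C)CCC(=O)[C@@H]1C | intermediate
19 | orcinol (5-methylbenzene-1,3-diol) | Cc1cc(O)cc(O)c1 | starting material
20 | 4-chloro-5-methylbenzene-1,3-diol | Cc1cc(O)cc(O)c1Cl | intermediate
21 | 2-chloro-1,5-bis(methoxymethoxy)-3-methylbenzene | COCOc1cc(C)c(Cl)c(OCOC)c1 | intermediate
22 | but-2-yn-1-ol | CC#CCO | starting material
23 | (E)-alkenylzirconocene chloride, O-diisobutylaluminium alkoxide (not isolated) | C/C(=C\CO[Al](CC(C)C)CC(C)C)[Zr](Cl)(C1C=CC=C1)C1C=CC=C1 | intermediate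
24 | (2E)-3-iodobut-2-en-1-ol | C/C(I)=C\CO | intermediate
25 | (2E)-1-bromo-3-iodobut-2-ene | C/C(I)=C\CBr | intermediate
26 | aryllithium from 21, lithium between the two methoxymethoxy groups (not isolated) | COCOc1cc(C)c(Cl)c(OCOC)c1[Li] | intermediate
27 | arylcopper from 26 (not isolated) | COCOc1cc(C)c(Cl)c(OCOC)c1[Cu] | intermediate
28 | 2-chloro-4-[(2E)-3-iodobut-2-en-1-yl]-3,5-bis(methoxymethoxy)-1-methylbenzene | COCOc1cc(C)c(Cl)c(OCOC)c1C/C=C(\C)I | intermediate
29 | 4-chloro-2-[(2E)-3-iodobut-2-en-1-yl]-5-methylbenzene-1,3-diol | Cc1cc(O)c(C/C=C(\C)I)c(O)c1Cl | intermediate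
30 | {[4-chloro-2-[(2E)-3-iodobut-2-en-1-yl]-5-methyl-1,3-phenylene]bis(oxy)}bis[tert-butyl(dimethyl)silane] | Cc1cc(O[Si](C)(C)C(C)(C)C)c(C/C=C(\C)I)c(O[Si](C)(C)C(C)(C)C)c1Cl | intermediate
31 | alkenylchromium dichloride from 30 (not isolated) | Cc1cc(O[Si](C)(C)C(C)(C)C)c(C/C=C(\C)[Cr](Cl)Cl)c(O[Si](C)(C)C(C)(C)C)c1Cl | intermediate
32 | (2R,3S,4R)-3-[(2S,3E)-5-{2,6-bis(tert-butyldimethylsilyloxy)-3-chloro-4-methylphenyl}-2-hydroxy-3-methylpent-3-en-1-yl]-2,3,4-trimethylcyclohexan-1-one | Cc1cc(O[Si](C)(C)C(C)(C)C)c(C/C=C(\C)[C@@H](O)C[C@@]2(C)[C@H](C)CCC(=O)[C@@H]2C)c(O[Si](C)(C)C(C)(C)C)c1Cl | intermediate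
33 | 4-chloro-2-[(2E,4S)-4-hydroxy-3-methyl-5-[(1S,2R,6R)-1,2,6-trimethyl-3-oxocyclohexyl]pent-2-en-1-yl]-5-methylbenzene-1,3-diol | Cc1cc(O)c(C/C=C(\C)[C@@H](O)C[C@@]2(C)[C@H](C)CCC(=O)[C@@H]2C)c(O)c1Cl | intermediate
34 | 5-chloro-2-hydroxy-3-[(2E,4S)-4-hydroxy-3-methyl-5-[(1S,2R,6R)-1,2,6-trimethyl-3-oxocyclohexyl]pent-2-en-1-yl]-6-methylcyclohexa-2,5-diene-1,4-dione | CC1=C(Cl)C(=O)C(C/C=C(\C)[C@@H](O)C[C@@]2(C)[C@H](C)CCC(=O)[C@@H]2C)=C(O)C1=O | target

**Step count.** Total: 21 steps. Longest linear sequence: 14 steps (steps 1 to 11, then 19 to 21).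

**Steps most likely to fail**

1. Step 8 (key step). The secondary radical may be reduced, or may abstract the allylic hydrogen at C2', faster than it cyclises, and the facial choice at the radical carbon C6' may be low. The fallback forms the same bond by a two-electron ring closure and sets C6' afterwards under thermodynamic control. It sets out from 12: Wacker oxidation (PdCl2, CuCl, O2, DMF/H2O) of the terminal alkene would give methyl (2Z,4R,5R)-5-(tert-butyldimethylsilyloxy)-3,4-dimethyl-8-oxonon-2-enoate F1. Kinetic deprotonation at the ketone methyl group (KHMDS, −78 °C) and trapping with PhNTf2 would give the enol triflate methyl (2Z,4R,5R)-5-(tert-butyldimethylsilyloxy)-3,4-dimethyl-8-(trifluoromethylsulfonyloxy)nona-2,8-dienoate F2. A reductive Heck cyclisation (Pd(OAc)2, PPh3, HCO2Na, DMF, 80 °C) would close the ring by 6-exo migratory insertion under the same allylic-strain control and give methyl 2-[(1R,2R,3R)-3-(tert-butyldimethylsilyloxy)-1,2-dimethyl-6-methylidenecyclohexyl]acetate F3. Hydrogen atom transfer hydrogenation of the exocyclic methylene (Mn(dpm)3, PhSiH3, t-BuOOH, i-PrOH), which favours the equatorial methyl, comes back to the route at 15.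

2. Step 19. Facial selectivity at the new carbinol may be poor, because only the reagent controls it and the ring stereocentres are remote. The fallback sets out from 18 and 30: coupling without chiral ligand (CrCl2, NiCl2 cat., DMSO) would give both carbinol epimers of (2R,3S,4R)-3-[(3E)-5-{2,6-bis(tert-butyldimethylsilyloxy)-3-chloro-4-methylphenyl}-2-hydroxy-3-methylpent-3-en-1-yl]-2,3,4-trimethylcyclohexan-1-one F4. MnO2 should oxidise only the allylic alcohol and give the enone (2R,3S,4R)-3-[(3E)-5-{2,6-bis(tert-butyldimethylsilyloxy)-3-chloro-4-methylphenyl}-3-methyl-2-oxopent-3-en-1-yl]-2,3,4-trimethylcyclohexan-1-one F5. Corey–Bakshi–Shibata reduction with (R)-2-methyl-CBS-oxazaborolidine and catecholborane at −78 °C, with the alkenyl group as the large substituent, should reduce the enone faster than the hindered ring ketone and comes back to the route at 32.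

3. Step 16. The arylcopper may react at the vinyl iodide, or halogen–metal exchange may compete with clean allylic substitution. The fallback sets out from 21: lithiation (n-BuLi, THF, 0 °C) and alkylation with 1-bromobut-2-yne would give 2-(but-2-yn-1-yl)-4-chloro-1,3-bis(methoxymethoxy)-5-methylbenzene F6. Hydrozirconation with Cp2Zr(H)Cl (zirconium to the less hindered, methyl-bearing alkyne carbon) followed by iodinolysis with I2 comes back to the route at 28.

**Further compounds**

F1 | step 8 | methyl (2Z,4R,5R)-5-(tert-butyldimethylsilyloxy)-3,4-dimethyl-8-oxonon-2-enoate | CC(=O)CC[C@@H](O[Si](C)(C)C(C)(C)C)[C@H](C)/C(C)=C\C(=O)OC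
F2 | step 8 | methyl (2Z,4R,5R)-5-(tert-butyldimethylsilyloxy)-3,4-dimethyl-8-(trifluoromethylsulfonyloxy)nona-2,8-dienoate | C=C(OS(=O)(=O)C(F)(F)F)CC[C@@H](O[Si](C)(C)C(C)(C)C)[C@H](C)/C(C)=C\C(=O)OC
F3 | step 8 | methyl 2-[(1R,2R,3R)-3-(tert-butyldimethylsilyloxy)-1,2-dimethyl-6-methylidenecyclohexyl]acetate | COC(=O)C[C@@]1(C)C(=C)CC[C@@H](O[Si](C)(C)C(C)(C)C)[C@@H]1C
F4 | step 19 | (2R,3S,4R)-3-[(3E)-5-{2,6-bis(tert-butyldimethylsilyloxy)-3-chloro-4-methylphenyl}-2-hydroxy-3-methylpent-3-en-1-yl]-2,3,4-trimethylcyclohexan-1-one, both carbinol epimers | Cc1cc(O[Si](C)(C)C(C)(C)C)c(C/C=C(\C)C(O)C[C@@]2(C)[C@H](C)CCC(=O)[C@@H]2C)c(O[Si](C)(C)C(C)(C)C)c1Cl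
F5 | step 19 | (2R,3S,4R)-3-[(3E)-5-{2,6-bis(tert-butyldimethylsilyloxy)-3-chloro-4-methylphenyl}-3-methyl-2-oxopent-3-en-1-yl]-2,3,4-trimethylcyclohexan-1-one | Cc1cc(O[Si](C)(C)C(C)(C)C)c(C/C=C(\C)C(=O)C[C@@]2(C)[C@H](C)CCC(=O)[C@@H]2C)c(O[Si](C)(C)C(C)(C)C)c1Cl
F6 | step 16 | 2-(but-2-yn-1-yl)-4-chloro-1,3-bis(methoxymethoxy)-5-methylbenzene | COCOc1cc(C)c(Cl)c(OCOC)c1CC#CC
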